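The plan cuts both bonds at the ring-fusion alkene, O1–C8a of the pyranone and C4a–C5 of the carbocycle. It exploits the fact that C4a=C8a, shared by both rings, carries the ring oxygen on C8a and the C5 carbinol on C4a, the pattern of an ynone C4(=O)–C4a≡C8a functionalised at both alkyne carbons. One chiral-base-triggered oxa-Michael/aldol domino should therefore close both rings and set C5 from an acyclic C26 7,9-dioxo-5-ynal, which holds an enolised 1,3-diketone, the ynone and a tethered aldehyde. This labile precursor is unveiled last, by a neutral double oxidation of a keto diol assembled by an aldol addition.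

Key step: step 8

Remark: C7 of compounds 9 and 10 is formed as a racemate and is removed by oxidation in step 7. Which pseudoenantiomer of the cinchona squaramide gives (5S) cannot be predicted for a new reaction, so both are to be screened and the configuration of 12 checked by Mosher ester analysis.

Step 1
Reactants: 1 (11Z)-hexadec-11-en-1-ol
Product: 2 (5Z)-16-iodohexadec-5-ene
Conditions: PPh3, I2, imidazole, CH2Cl2, 0 °C → rt (phosphine–iodine adduct formed before 1 is added, dark)
Reagents that add atoms: iodine, II
Why: Appel-type iodination turns the primary alcohol into the iodide by SN2 displacement of an alkoxyphosphonium ion, and the isolated Z-alkene should stay untouched because no free iodine remains once the adduct is preformed.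

Step 2
Reactants: 2 (5Z)-16-iodohexadec-5-ene; 3 acetone N,N-dimethylhydrazone
Product: 5 (14Z)-nonadec-14-en-2-one, via alkylated dimethylhydrazone 4 (not isolated)
Conditions: 3, LDA, THF, 0 °C; 2, −78 °C → rt; then 2 M aq HCl, THF, rt
Reagents that add atoms: water, O
Why: Azaenolate alkylation of a dimethylhydrazone: the lithiated symmetrical acetone hydrazone should be monoalkylated by the primary iodide (SN2), and dilute aqueous acid then hydrolyses the C=N bond to the methyl ketone without harming the Z-alkene.

Step 3
Reactants: 6 hex-5-yn-1-ol
Product: 7 tert-butyl(hex-5-yn-1-yloxy)dimethylsilane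
Conditions: TBSCl, imidazole, CH2Cl2, 0 °C → rt
Reagents that add atoms: tert-butyldimethylsilyl chloride, CC(C)(C)[Si](C)(C)Cl
Why: Imidazole-promoted silylation of a primary alcohol gives a TBS ether that withstands the organolithium steps that follow.

Step 4
Reactants: 7 tert-butyl(hex-5-yn-1-yloxy)dimethylsilane
Product: 8 7-[(tert-butyldimethylsilyl)oxy]hept-2-ynal
Conditions: n-BuLi, THF, −78 °C; DMF, −78 °C → rt; inverse quench into 10% aq KH2PO4/MTBE, 0 °C
Reagents that add atoms: N,N-dimethylformamide, CN(C)C=O
Why: Formylation of a lithium acetylide with DMF, with the inverse quench into phosphate buffer so that the hemiaminal collapses while the liberated dimethylamine is protonated and cannot add to the ynal.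

Step 5
Reactants: 5 (14Z)-nonadec-14-en-2-one; 8 7-[(tert-butyldimethylsilyl)oxy]hept-2-ynal
Product: 9 (21Z)-1-[(tert-butyldimethylsilyl)oxy]-7-hydroxyhexacos-21-en-5-yn-9-one (racemic at C7)
Conditions: LDA, THF, −78 °C, 5 added slowly; then 8, −78 °C; AcOH/THF quench at −78 °C
Reagents that add atoms: none
Why: Directed aldol addition: LDA should remove a methyl proton of the ketone kinetically and the lithium enolate should add 1,2 to the non-enolisable ynal at −78 °C, the new carbinol centre C7 arising as a racemate that is oxidised away in step 7.

Step 6
Reactants: 9 (21Z)-1-[(tert-butyldimethylsilyl)oxy]-7-hydroxyhexacos-21-en-5-yn-9-one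
Product: 10 (21Z)-1,7-dihydroxyhexacos-21-en-5-yn-9-one (racemic at C7)
Conditions: HF·pyridine, pyridine, THF, 0 °C → rt
Reagents that add atoms: none
Why: Buffered fluoride desilylation cleaves the primary TBS ether under weakly acidic conditions and so avoids the retro-aldol cleavage or dehydration of the β-hydroxy ketone that basic fluoride could cause.

Step 7
Reactants: 10 (21Z)-1,7-dihydroxyhexacos-21-en-5-yn-9-one
Product: 11 (21Z)-7,9-dioxohexacos-21-en-5-ynal
Conditions: Dess–Martin periodinane (2.5 equiv), NaHCO3, CH2Cl2, 0 °C → rt; aq Na2S2O3/NaHCO3 wash, short silica plug, used at once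
Reagents that add atoms: none
Why: Dess–Martin oxidation should take the primary alcohol to the aldehyde and the propargylic β-hydroxy ketone to the enolised 1,3-diketone in one buffered operation, so that the base-labile alkyne-dione never meets fluoride, amine or strong acid before the key step.

Step 8
Reactants: 11 (21Z)-7,9-dioxohexacos-21-en-5-ynal
Product: 12 (5S)-2-[(12Z)-heptadec-12-en-1-yl]-5-hydroxy-5,6,7,8-tetrahydro-4H-chromen-4-one
Conditions: 9-amino(9-deoxy)epi-cinchona 3,5-bis(trifluoromethyl)phenyl squaramide (10 mol %, quinine- or quinidine-derived pseudoenantiomer as chosen by screening), toluene (0.01 M), 4 Å MS, −40 °C, slow addition of 11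
Reagents that add atoms: none
Why: Proposed new method: the quinuclidine nitrogen should deprotonate the enolised 1,3-diketone, and the enolate oxygen on C2 (chromenone numbering of 12 used for 11) adds to the ynone β-carbon C8a while the electron density that builds up at C4a, held in an in-plane sp2 orbital because a six-membered ring cannot hold a linear allenolate, is taken up by the squaramide-bound formyl carbon C5 lying cis to it on the four-atom tether, after which the alkoxide is protonated by the ammonium ion and the catalyst is released. The closest known reaction types are the halo-aldol and Morita–Baylis–Hillman-type conjugate addition–aldol cyclisations of ω-formyl ynones and the base- or acid-induced 6-endo cyclisation of 1-alkyne-3,5-diones to 4-pyranones. The pyranone closes 6-endo-dig (O1–C8a) and the carbocycle 6-exo-trig at the formyl group (C4a–C5). The single new stereocentre C5 is controlled by the catalyst, whose squaramide N–H bonds fix one enantioface of the aldehyde towards the ion-paired nucleophile, the substrate itself being achiral. The step needs O- over C-attack of the diketonate, 6-endo over 5-exo addition and C–C bond formation ahead of protonation at C4a: the first two follow from ring strain (C3 cannot reach the alkyne) and from the ynone polarisation (5-exo attack at C4a would be anti-Michael), the third from the tether that parks the activated aldehyde where the carbanion develops, helped by low temperature, a non-polar solvent and high dilution. Protonation at C4a would give only an achiral, separable monocyclic pyranone aldehyde, and 12 cannot revert by retro-aldol cleavage because that would demand a vinyl anion, so the configuration at C5 is not eroded.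

Compound list
1 | (11Z)-hexadec-11-en-1-ol | CCCC/C=C\CCCCCCCCCCO | starting material
2 | (5Z)-16-iodohexadec-5-ene | CCCC/C=C\CCCCCCCCCCI | intermediate
3 | acetone N,N-dimethylhydrazone | CC(C)=NN(C)C | starting material
4 | (14Z)-nonadec-14-en-2-one N,N-dimethylhydrazone (not isolated) | CCCC/C=C\CCCCCCCCCCCC(C)=NN(C)C | intermediate
5 | (14Z)-nonadec-14-en-2-one | CCCC/C=C\CCCCCCCCCCCC(C)=O | intermediate
6 | hex-5-yn-1-ol | C#CCCCCO | starting material
7 | tert-butyl(hex-5-yn-1-yloxy)dimethylsilane | C#CCCCCO[Si](C)(C)C(C)(C)C | intermediate
8 | 7-[(tert-butyldimethylsilyl)oxy]hept-2-ynal | O=CC#CCCCCO[Si](C)(C)C(C)(C)C | intermediate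
9 | (21Z)-1-[(tert-butyldimethylsilyl)oxy]-7-hydroxyhexacos-21-en-5-yn-9-one, racemic at C7 | CCCC/C=C\CCCCCCCCCCCC(=O)CC(O)C#CCCCCO[Si](C)(C)C(C)(C)C | intermediate
10 | (21Z)-1,7-dihydroxyhexacos-21-en-5-yn-9-one, racemic at C7 | CCCC/C=C\CCCCCCCCCCCC(=O)CC(O)C#CCCCCO | intermediate
11 | (21Z)-7,9-dioxohexacos-21-en-5-ynal | CCCC/C=C\CCCCCCCCCCCC(=O)CC(=O)C#CCCCC=O | intermediate
12 | (5S)-2-[(12Z)-heptadec-12-en-1-yl]-5-hydroxy-5,6,7,8-tetrahydro-4H-chromen-4-one | CCCC/C=C\CCCCCCCCCCCc1cc(=O)c2c(o1)CCC[C@@H]2O | target

Total step count: 8. Longest linear sequence: 6 steps (steps 1, 2, 5, 6, 7, 8; the branch through steps 3 and 4 is equally long).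

Steps most likely to fail

Step 8. Proton transfer to C4a may outrun C–C bond formation, so that ring closure stops after the pyranone. Intermolecular Knoevenagel-type condensation of the diketone with the aldehyde may compete, or the catalyst may discriminate the aldehyde faces poorly. The fallback uses known chemistry only, sets out from iodide 2 and comes back to the route at 12.
- Malonic ester alkylation of 2 (dimethyl malonate, NaH, THF/DMF) should give dimethyl 2-[(11Z)-hexadec-11-en-1-yl]propanedioate F1.
- Krapcho demethoxycarbonylation (LiCl, wet DMSO, heat) converts it into methyl (13Z)-octadec-13-enoate F2.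
- Claisen condensation of F2 with the dianion of commercial 2-acetylcyclohexane-1,3-dione (LDA, 3 equiv, THF), acylating the acetyl carbon, gives 2-[(15Z)-3-oxoicos-15-enoyl]cyclohexane-1,3-dione F3.
- Acid cyclodehydration of this 1,3,5-tricarbonyl array (trifluoroacetic acid, CH2Cl2) closes the pyranone to 2-[(12Z)-heptadec-12-en-1-yl]-7,8-dihydro-4H-chromene-4,5(6H)-dione F4.
- Noyori asymmetric transfer hydrogenation of the C5 ketone (RuCl(p-cymene)[(S,S)-TsDPEN], HCO2H/Et3N) is expected, by analogy with 1-tetralone, to give the (5S)-alcohol 12. A transfer hydrogenation is chosen because a borane-based reduction would hydroborate the Z-alkene, and the doubly vinylogous C4 carbonyl should not react.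

Step 7. Excess periodinane may over-oxidise the freshly formed enolised diketone at C8, or the diketo-ynal may cyclise during oxidation and work-up. The fallback sets out from diol 10 and comes back at 11, splitting the global oxidation into two orthogonal events with a different order of functional-group generation.
- TEMPO/PhI(OAc)2 (CH2Cl2, rt) oxidises only the primary alcohol and should give (21Z)-7-hydroxy-9-oxohexacos-21-en-5-ynal F5.
- Activated MnO2 (CH2Cl2, rt), a neutral heterogeneous oxidant selective for propargylic alcohols, then generates the 1,3-diketone last and leaves the aldehyde and the enolised diketone alone, giving 11.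

Step 5. Proton exchange between enolate and unreacted ketone may scramble the enolate regiochemistry, the enolate may add in conjugate fashion to the ynal, or the aldolate may undergo retro-aldol cleavage on warming. The fallback sets out from ketone 5 and comes back at 9, replacing the basic enolate addition by a Lewis-acid-mediated one.
- The kinetic enolate of 5 is trapped (LDA, TMSCl, THF, −78 °C) as trimethyl{[(14Z)-nonadeca-1,14-dien-2-yl]oxy}silane F6, whose regiochemistry can be checked before use.
- Mukaiyama aldol addition of F6 to ynal 8 (BF3·OEt2, CH2Cl2, −78 °C) should give 9 after aqueous work-up.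

Further compounds
F1 | step 8 | dimethyl 2-[(11Z)-hexadec-11-en-1-yl]propanedioate | CCCC/C=C\CCCCCCCCCCC(C(=O)OC)C(=O)OC
F2 | step 8 | methyl (13Z)-octadec-13-enoate | CCCC/C=C\CCCCCCCCCCCC(=O)OC
F3 | step 8 | 2-[(15Z)-3-oxoicos-15-enoyl]cyclohexane-1,3-dione | CCCC/C=C\CCCCCCCCCCCC(=O)CC(=O)C1C(=O)CCCC1=O
F4 | step 8 | 2-[(12Z)-heptadec-12-en-1-yl]-7,8-dihydro-4H-chromene-4,5(6H)-dione | CCCC/C=C\CCCCCCCCCCCc1cc(=O)c2c(o1)CCCC2=O
F5 | step 7 | (21Z)-7-hydroxy-9-oxohexacos-21-en-5-ynal | CCCC/C=C\CCCCCCCCCCCC(=O)CC(O)C#CCCCC=O
F6 | step 5 | trimethyl{[(14Z)-nonadeca-1,14-dien-2-yl]oxy}silane | CCCC/C=C\CCCCCCCCCCCC(=C)O[Si](C)(C)C
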